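Next on this bench: three flasks are running, and the thing to watch in them is how fast left-handed product turns into its mirror image.

| flask | left-handed substrate | right-handed substrate | gas | temperature | remark | time |
|---|---|---|---|---|---|---|
| south-west | 0.17 M | 0.17 M | 97 mM (held) | 40 °C | run made earlier |  |
| south | 0.38 M | 0.38 M | 97 mM (held) | 58 °C | run made earlier |  |
| blue | 0.25 M | 0.25 M | 97 mM (held) | 70 °C |  | 20 min |
| violet | 0.25 M | 0.25 M | 97 mM (held) | 45 °C |  | 20 min |
| red | 0.25 M | 0.25 M | 97 mM (held) |  | at 45 °C until 10 min, from then on at 70 °C | 20 min |

| run | time / min | left-handed product / % | left-handed substrate / % |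
|---|---|---|---|
| south-west | 6.00 | 28.5 | 32.0 |
| south-west | 12.0 | 46.1 | 24.0 |
| south-west | 25.0 | 67.6 | 12.0 |
| south-west | 60.0 | 73.9 | 1.2 |
| south | 8.00 | 59.2 | 12.3 |
| south | 15.0 | 64.3 | 4.8 |
| south | 20.0 | 61.6 | 0 |
| south | 25.0 | 57.4 | 2.4 |

(each reading ± 1 percentage point)

- the flask with the highest amount of left-handed product, in percent of the left-handed substrate and right-handed substrate together charged ("all alike" if they lie within 1.5 percentage points) (blue / violet / red / all alike)
- final left-handed product, as a percentage of the left-handed substrate and right-handed substrate together charged, in blue
- final left-handed product, as a percentage of the left-handed substrate and right-handed substrate together charged, in violet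
- final left-handed product, as a percentage of the left-handed substrate and right-handed substrate together charged, in red

Watch the surplus of left-handed over right-handed product. Once no new product forms, it decays exponentially, so its rate constant is the logarithm of the ratio of two readings, divided by the time between them. In the south run, late on, I read the left-handed product above half falling at 0.0899 min⁻¹. In the south-west run, taking right-handed product by difference and the surplus as a share of product, I read 0.0119 min⁻¹. The two runs differ in charge too, but I put that rise down to temperature and spread it evenly, so I reckon 0.347 min⁻¹ at 70 °C and 0.0208 min⁻¹ at 45 °C. At 70 °C that gives 2.00 min for the excess half-life (racemisation half-life), the time in which the surplus halves.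

Do not raise violet's bath: at 45 °C its half-life of 33.3 min is longer than the 20 min run, so you will find surplus standing. Red's hot stage of 10.0 min is longer than 2.00 min, so I reckon 3.11% of the surplus standing at the change to be left of it at the end.

The forecast reads the fall the same way, “which I read as product racemisation, since the products are mirror images”, but takes 0.28 per minute where I take 0.347 min⁻¹. It gives 51% in blue, 67% in violet and 53.5% in red, with violet highest.

Blue gives 50.3%, violet 67.8% and red 52.3%, so violet is highest.

    left-handed substrate ⇌ right-handed substrate (k = 0.140 s⁻¹, Ea = 99.0 kJ mol⁻¹)
    gas ⇌ reagent, rate k2*(csat - [reagent]) (kL = 0.230 s⁻¹)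
    reagent ⇌ dormant form (K = 28.0, k = 0.00340 s⁻¹, Ea = 102 kJ mol⁻¹, ΔH = −19.0 kJ mol⁻¹)
    reagent + left-handed substrate → left-handed product (k = 0.120 M⁻¹ s⁻¹, Ea = 52.0 kJ mol⁻¹)
    left-handed product ⇌ right-handed product (k = 0.00290 s⁻¹, Ea = 98.0 kJ mol⁻¹)
    reagent + right-handed substrate → right-handed product (k = 0.00520 M⁻¹ s⁻¹, Ea = 78.0 kJ mol⁻¹)
    (constants at 70 °C)

In red, the relaxation half-life of the two products at the second temperature is 1.99 min, short against the hot stage of 10.0 min. Red goes from 49.6% left-handed and 4.39% right-handed product at the change to 52.3% and 46.3% at the end. Read red at 12 min instead: a half-life of 2.00 min leaves 23 percentage points of the surplus at the change, and the computed flask shows 56.7% against 19.8%, a larger surplus of 37 points, with the two substrates together down from 46.1% to 23.4% over those minutes.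

The runs are calculated with made-up constants.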